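## Retrosynthetic overview

1. The target comes from its 5,7-dimethoxy analogue by chelation-controlled cleavage of the 5-O-methyl group (last step).
2. The C2–C1′ bond is cut: 4-methoxyresorcinol (ring B, from resorcinol) adds enantioselectively to C2 of a 5,7-dimethoxy-8-lavandulylchromone, which sets C2.
3. The chromone (ring C closed on ring A) comes from a 2-(MOM-oxy)acetophenone (DMF-DMA, then acid), made by directed ortho-lithiation and acylation.
4. The lavandulyl chain is grown on ring A by three successive 1,2-shifts of carbon from boron to carbon: aryllithium + ClCH2Bpin; a Pd-catalysed conjunctive coupling (key step, sets the side-chain stereocentre); Zweifel isopropenylation.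
5. Ring A comes from resorcinol (methylation, meta C–H borylation/oxidation, MOM ether). Ring order: A first, then C, with ring B attached last.

Assumption: the catalyst antipodes named in steps 5 and 11 are taken to give (R)-12 and (2S)-28; if either sense proves opposite, the mirror-image catalyst is used.

## Route

Step 1
Reactants: 1 resorcinol
Product: 2 1,3-dimethoxybenzene
Conditions: MeI (2.5 equiv), K2CO3, acetone, reflux
Reagents that add atoms: iodomethane, CI
Why: Double Williamson O-methylation of the two phenols is a standard, high-yielding ether synthesis with no selectivity issue.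

Step 2
Reactants: 2 1,3-dimethoxybenzene
Product: 4 3,5-dimethoxyphenol, via aryl boronic ester 3 (not isolated)
Conditions: [Ir(OMe)(cod)]2 (1 mol%), 4,4′-di-tert-butyl-2,2′-bipyridine (2 mol%), B2pin2, THF, 80 °C; then KHSO5 (as 2KHSO5·KHSO4·K2SO4), acetone/H2O, rt
Reagents that add atoms: bis(pinacolato)diboron, CC1(C)OB(OC1(C)C)B2OC(C)(C)C(C)(C)O2 (boron group of 3 only); potassium peroxymonosulfate, [K+].[O-]S(=O)(=O)OO (phenol oxygen of 4)
Why: Sterically controlled iridium-catalysed C–H borylation goes to C5, the only position not ortho to a methoxy group, and the boronic ester is oxidised in the same pot by a 1,2-shift of the aryl group from boron to oxygen (one-pot C–H borylation/oxidation).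

Step 3
Reactants: 4 3,5-dimethoxyphenol
Product: 5 1,3-dimethoxy-5-(methoxymethoxy)benzene
Conditions: MOMCl, iPr2NEt, CH2Cl2, 0 °C → rt
Reagents that add atoms: chloromethyl methyl ether, COCCl
Why: Standard MOM ether formation gives the ortho-directing group needed for both later lithiations.

Step 4
Reactants: 5 1,3-dimethoxy-5-(methoxymethoxy)benzene
Product: 8 2-[2,4-dimethoxy-6-(methoxymethoxy)benzyl]-4,4,5,5-tetramethyl-1,3,2-dioxaborolane, via aryllithium 6 (not isolated), via chloromethyl borate 7 (not isolated)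
Conditions: n-BuLi (1.1 equiv), THF, 0 °C → rt; ClCH2Bpin (1.2 equiv), −78 °C → rt
Reagents that add atoms: n-butyllithium, [Li]CCCC (lithium of 6 and 7 only); 2-(chloromethyl)-4,4,5,5-tetramethyl-1,3,2-dioxaborolane, ClCB1OC(C)(C)C(C)(C)O1
Why: Directed ortho-metalation occurs at the position flanked by OMOM and OMe (the two ortho positions of the OMOM group are equivalent), and in borate 7 the aryl group shifts 1,2 from boron to the CH2Cl carbon with loss of chloride (Matteson-type homologation), which installs the benzylic carbon.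

Step 5
Reactants: 8 2-[2,4-dimethoxy-6-(methoxymethoxy)benzyl]-4,4,5,5-tetramethyl-1,3,2-dioxaborolane; 9 vinylmagnesium chloride; 10 1-bromo-2-methylprop-1-ene
Product: 12 2-{(2R)-1-[2,4-dimethoxy-6-(methoxymethoxy)phenyl]-5-methylhex-4-en-2-yl}-4,4,5,5-tetramethyl-1,3,2-dioxaborolane, via vinyl borate 11 (not isolated)
Conditions: 9 (1.05 equiv), THF, 0 °C → rt; then Pd(OAc)2 (2 mol%), (αR,αR)-2,2′-bis[α-(dimethylamino)benzyl]-(Sp,Sp)-1,1′-bis[bis(4-methoxy-3,5-dimethylphenyl)phosphino]ferrocene (MandyPhos, 2.4 mol%), NaOSO2CF3 (2 equiv), 10 (1.2 equiv), THF/DMSO, 60 °C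
Reagents that add atoms: none
Why: In this enantioselective conjunctive cross-coupling the alkenylpalladium bromide formed from 10 binds the vinyl group of borate 11 and triggers a 1,2-shift of the benzyl group from boron to the α-carbon on the face chosen by the chiral ligand, and reductive elimination then joins the β-carbon to the 2-methylprop-1-enyl group, so the (R) side-chain stereocentre and two C–C bonds are made in one step.

Step 6
Reactants: 12 2-{(2R)-1-[2,4-dimethoxy-6-(methoxymethoxy)phenyl]-5-methylhex-4-en-2-yl}-4,4,5,5-tetramethyl-1,3,2-dioxaborolane; 13 2-bromopropene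
Product: 17 1,5-dimethoxy-3-(methoxymethoxy)-2-[(2R)-5-methyl-2-(prop-1-en-2-yl)hex-4-en-1-yl]benzene, via isopropenyllithium 14 (not isolated), via isopropenyl borate 15 (not isolated), via iodo boronic ester 16 (not isolated)
Conditions: 13, t-BuLi (2 equiv to 13), THF, −78 °C; add 12, −78 → 0 °C; I2, MeOH, −78 °C; NaOMe, MeOH, −78 °C → rt
Reagents that add atoms: tert-butyllithium, [Li]C(C)(C)C (lithium of 14 and 15 only); iodine, [I][I] (iodine of 16 only)
Why: In this Zweifel olefination iodine activates the isopropenyl group of borate 15, the secondary alkyl group shifts 1,2 from boron to carbon with retention of configuration, and methoxide-induced anti elimination of boron and iodide from 16 gives the isopropenyl group, so the stereocentre is carried over unchanged (descriptor stays R).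

Step 7
Reactants: 17 1,5-dimethoxy-3-(methoxymethoxy)-2-[(2R)-5-methyl-2-(prop-1-en-2-yl)hex-4-en-1-yl]benzene; 18 N-methoxy-N-methylacetamide
Product: 21 1-{4,6-dimethoxy-2-(methoxymethoxy)-3-[(2R)-5-methyl-2-(prop-1-en-2-yl)hex-4-en-1-yl]phenyl}ethan-1-one, via aryllithium 19 (not isolated), via lithium hemiaminal adduct 20 (not isolated)
Conditions: n-BuLi (1.1 equiv), THF, 0 °C; 18, −78 → 0 °C; then H2O
Reagents that add atoms: n-butyllithium, [Li]CCCC (lithium of 19 and 20 only)
Why: The second directed ortho-metalation takes the only remaining position ortho to OMOM (between OMOM and OMe), and acylation with the Weinreb amide stops at the chelated adduct 20, which gives the methyl ketone on work-up (Weinreb ketone synthesis).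

Step 8
Reactants: 21 1-{4,6-dimethoxy-2-(methoxymethoxy)-3-[(2R)-5-methyl-2-(prop-1-en-2-yl)hex-4-en-1-yl]phenyl}ethan-1-one
Product: 24 5,7-dimethoxy-8-[(2R)-5-methyl-2-(prop-1-en-2-yl)hex-4-en-1-yl]-4H-chromen-4-one, via enaminone 22 (not isolated), via phenol enaminone 23 (not isolated)
Conditions: DMF-DMA (3 equiv), toluene, 100 °C; evaporate; then HCl (2 M) in MeOH, 45 °C
Reagents that add atoms: N,N-dimethylformamide dimethyl acetal, COC(OC)N(C)C
Why: Condensation with DMF-DMA gives the enaminone, HCl removes the MOM group ortho to the carbonyl, and the freed phenol adds to the β-carbon and expels dimethylamine (enaminone route to chromones); only one chromone can form because the other ortho oxygen is a methyl ether.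

Step 9
Reactants: 1 resorcinol
Product: 25 4-bromobenzene-1,3-diol
Conditions: NBS (1.0 equiv), CH2Cl2/MeCN, −30 °C → rt
Reagents that add atoms: N-bromosuccinimide, O=C1CCC(=O)N1Br
Why: Electrophilic aromatic bromination with one equivalent of NBS at low temperature goes to C4, which is ortho to one hydroxyl and para to the other.

Step 10
Reactants: 25 4-bromobenzene-1,3-diol
Product: 26 4-methoxybenzene-1,3-diol
Conditions: NaOMe (5 equiv), CuBr (10 mol%), MeOH/DMF, 110 °C; then dilute aq. HCl
Reagents that add atoms: sodium methoxide, [Na+].[O-]C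
Why: Copper-catalysed methoxylation of the aryl bromide (Ullmann-type C–O coupling) is the method used for bromophenols such as 5-bromovanillin.

Step 11
Reactants: 24 5,7-dimethoxy-8-[(2R)-5-methyl-2-(prop-1-en-2-yl)hex-4-en-1-yl]-4H-chromen-4-one; 26 4-methoxybenzene-1,3-diol
Product: 28 (2S)-2-(2,4-dihydroxy-5-methoxyphenyl)-5,7-dimethoxy-8-[(2R)-5-methyl-2-(prop-1-en-2-yl)hex-4-en-1-yl]-2,3-dihydro-4H-chromen-4-one, via enol 27 (not isolated)
Conditions: (R)-3,3′-bis(2,4,6-triisopropylphenyl)-1,1′-binaphthalene-2,2′-diyl N-(trifluoromethylsulfonyl)phosphoramide (10 mol%), 26 (1.5 equiv), 5 Å MS, CH2Cl2/toluene 1:1, −20 → 0 °C; NaHCO3 quench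
Reagents that add atoms: none
Why: Proposed new method: a chiral Brønsted acid-catalysed enantioselective conjugate Friedel–Crafts arylation of a chromone by a free phenol, in which the acid protonates the C4 carbonyl of 24 to a 4-hydroxybenzopyrylium ion held in a contact ion pair by the chiral phosphoramidate, C6 of 26 (ortho to one OH, para to the other, the most nucleophilic unhindered site) attacks C2 while its phenolic OH is hydrogen-bonded to the same anion so that one face is attacked and the C2–C1′ bond and the 2S centre are formed, rearomatisation returns the proton to the catalyst and enol 27 tautomerises to the flavanone; the closest known reactions are chiral phosphoric acid-catalysed Friedel–Crafts reactions of phenols with ortho-quinone methides and oxocarbenium ions, enantioselective additions of silyl ketene acetals to 4-silyloxybenzopyrylium ions under chiral anion-binding catalysis, and the rhodium- or palladium-catalysed asymmetric 1,4-addition of arylboronic acids to chromones, which makes the same bond.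

Step 12
Reactants: 28 (2S)-2-(2,4-dihydroxy-5-methoxyphenyl)-5,7-dimethoxy-8-[(2R)-5-methyl-2-(prop-1-en-2-yl)hex-4-en-1-yl]-2,3-dihydro-4H-chromen-4-one
Product: 30 (2S)-2-(2,4-dihydroxy-5-methoxyphenyl)-5-hydroxy-7-methoxy-8-[(2R)-5-methyl-2-(prop-1-en-2-yl)hex-4-en-1-yl]-2,3-dihydro-4H-chromen-4-one, via magnesium phenolate 29 (not isolated)
Conditions: MgI2·OEt2 (4 equiv), THF, 50 °C; then H2O
Reagents that add atoms: magnesium diiodide, I[Mg]I (magnesium and iodine of 29 only)
Why: Magnesium chelates the C4 carbonyl and the peri 5-methoxy oxygen and iodide removes that methyl group by SN2 to give chelate 29, while the non-chelated 7- and 5′-methoxy groups, both alkenes and both stereocentres are untouched (chelation-controlled selective 5-O-demethylation of a 5-methoxyflavanone).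

## Compound list

1 | resorcinol (benzene-1,3-diol) | Oc1cccc(O)c1 | starting material
2 | 1,3-dimethoxybenzene | COc1cccc(OC)c1 | intermediate
3 | 2-(3,5-dimethoxyphenyl)-4,4,5,5-tetramethyl-1,3,2-dioxaborolane | COc1cc(OC)cc(c1)B2OC(C)(C)C(C)(C)O2 | intermediate
4 | 3,5-dimethoxyphenol | COc1cc(O)cc(OC)c1 | intermediate
5 | 1,3-dimethoxy-5-(methoxymethoxy)benzene | COCOc1cc(OC)cc(OC)c1 | intermediate
6 | [2,4-dimethoxy-6-(methoxymethoxy)phenyl]lithium | [Li]c1c(OC)cc(OC)cc1OCOC | intermediate
7 | lithium (chloromethyl)[2,4-dimethoxy-6-(methoxymethoxy)phenyl](pinacolato)borate | [Li+].ClC[B-]1(OC(C)(C)C(C)(C)O1)c2c(OC)cc(OC)cc2OCOC | intermediate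
8 | 2-[2,4-dimethoxy-6-(methoxymethoxy)benzyl]-4,4,5,5-tetramethyl-1,3,2-dioxaborolane | COCOc1cc(OC)cc(OC)c1CB2OC(C)(C)C(C)(C)O2 | intermediate
9 | vinylmagnesium chloride | C=C[Mg]Cl | starting material
10 | 1-bromo-2-methylprop-1-ene | CC(C)=CBr | starting material
11 | chloromagnesium [2,4-dimethoxy-6-(methoxymethoxy)benzyl](ethenyl)(pinacolato)borate | C=C[B-]1(OC(C)(C)C(C)(C)O1)Cc2c(OC)cc(OC)cc2OCOC.[Mg+]Cl | intermediate
12 | 2-{(2R)-1-[2,4-dimethoxy-6-(methoxymethoxy)phenyl]-5-methylhex-4-en-2-yl}-4,4,5,5-tetramethyl-1,3,2-dioxaborolane | CC1(C)OB(OC1(C)C)[C@H](CC=C(C)C)Cc2c(OC)cc(OC)cc2OCOC | intermediate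
13 | 2-bromopropene | CC(Br)=C | starting material
14 | isopropenyllithium (prop-1-en-2-yllithium) | [Li]C(C)=C | intermediate
15 | lithium {(2R)-1-[2,4-dimethoxy-6-(methoxymethoxy)phenyl]-5-methylhex-4-en-2-yl}(prop-1-en-2-yl)(pinacolato)borate | [Li+].C=C(C)[B-]1(OC(C)(C)C(C)(C)O1)[C@H](CC=C(C)C)Cc2c(OC)cc(OC)cc2OCOC | intermediate
16 | 2-{(3R)-3-[2,4-dimethoxy-6-(methoxymethoxy)benzyl]-1-iodo-2,6-dimethylhept-5-en-2-yl}-4,4,5,5-tetramethyl-1,3,2-dioxaborolane (both configurations at C2) | ICC(C)(B1OC(C)(C)C(C)(C)O1)[C@H](CC=C(C)C)Cc2c(OC)cc(OC)cc2OCOC | intermediate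
17 | 1,5-dimethoxy-3-(methoxymethoxy)-2-[(2R)-5-methyl-2-(prop-1-en-2-yl)hex-4-en-1-yl]benzene | C=C(C)[C@H](CC=C(C)C)Cc1c(OC)cc(OC)cc1OCOC | intermediate
18 | N-methoxy-N-methylacetamide | CC(=O)N(C)OC | starting material
19 | {4,6-dimethoxy-2-(methoxymethoxy)-3-[(2R)-5-methyl-2-(prop-1-en-2-yl)hex-4-en-1-yl]phenyl}lithium | C=C(C)[C@H](CC=C(C)C)Cc1c(OC)cc(OC)c([Li])c1OCOC | intermediate
20 | lithium 1-{4,6-dimethoxy-2-(methoxymethoxy)-3-[(2R)-5-methyl-2-(prop-1-en-2-yl)hex-4-en-1-yl]phenyl}-1-[methoxy(methyl)amino]ethan-1-olate (both configurations at the new carbon) | C=C(C)[C@H](CC=C(C)C)Cc1c(OC)cc(OC)c(C(C)(O[Li])N(C)OC)c1OCOC | intermediate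
21 | 1-{4,6-dimethoxy-2-(methoxymethoxy)-3-[(2R)-5-methyl-2-(prop-1-en-2-yl)hex-4-en-1-yl]phenyl}ethan-1-one | C=C(C)[C@H](CC=C(C)C)Cc1c(OC)cc(OC)c(C(C)=O)c1OCOC | intermediate
22 | (2E)-1-{4,6-dimethoxy-2-(methoxymethoxy)-3-[(2R)-5-methyl-2-(prop-1-en-2-yl)hex-4-en-1-yl]phenyl}-3-(dimethylamino)prop-2-en-1-one | C=C(C)[C@H](CC=C(C)C)Cc1c(OC)cc(OC)c(C(=O)/C=C/N(C)C)c1OCOC | intermediate
23 | (2E)-3-(dimethylamino)-1-{2-hydroxy-4,6-dimethoxy-3-[(2R)-5-methyl-2-(prop-1-en-2-yl)hex-4-en-1-yl]phenyl}prop-2-en-1-one | C=C(C)[C@H](CC=C(C)C)Cc1c(OC)cc(OC)c(C(=O)/C=C/N(C)C)c1O | intermediate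
24 | 5,7-dimethoxy-8-[(2R)-5-methyl-2-(prop-1-en-2-yl)hex-4-en-1-yl]-4H-chromen-4-one | C=C(C)[C@H](CC=C(C)C)Cc1c(OC)cc(OC)c2c1OC=CC2=O | intermediate
25 | 4-bromobenzene-1,3-diol | Oc1ccc(Br)c(O)c1 | intermediate
26 | 4-methoxybenzene-1,3-diol | COc1ccc(O)cc1O | intermediate
27 | (2S)-2-(2,4-dihydroxy-5-methoxyphenyl)-5,7-dimethoxy-8-[(2R)-5-methyl-2-(prop-1-en-2-yl)hex-4-en-1-yl]-2H-chromen-4-ol | C=C(C)[C@H](CC=C(C)C)Cc1c(OC)cc(OC)c2c1O[C@H](c1cc(OC)c(O)cc1O)C=C2O | intermediate
28 | (2S)-2-(2,4-dihydroxy-5-methoxyphenyl)-5,7-dimethoxy-8-[(2R)-5-methyl-2-(prop-1-en-2-yl)hex-4-en-1-yl]-2,3-dihydro-4H-chromen-4-one | C=C(C)[C@H](CC=C(C)C)Cc1c(OC)cc(OC)c2c1O[C@H](c1cc(OC)c(O)cc1O)CC2=O | intermediate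
29 | iodomagnesium 5-phenolate of 30 (carbonyl-chelated) | C=C(C)[C@H](CC=C(C)C)Cc1c(OC)cc(O[Mg]I)c2c1O[C@H](c1cc(OC)c(O)cc1O)CC2=O | intermediate
30 | (2S)-2-(2,4-dihydroxy-5-methoxyphenyl)-5-hydroxy-7-methoxy-8-[(2R)-5-methyl-2-(prop-1-en-2-yl)hex-4-en-1-yl]-2,3-dihydro-4H-chromen-4-one | C=C(C)[C@H](CC=C(C)C)Cc1c(OC)cc(O)c2c1O[C@H](c1cc(OC)c(O)cc1O)CC2=O | target

## Step count and risks

Total steps: 12. Longest linear sequence: 10 steps (steps 1–8, 11 and 12, from resorcinol); steps 9 and 10 make the ring B partner.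

Steps most likely to fail:

**Step 11 (the new arylation).** The acid may be too weak to activate the electron-rich chromone, may protonate the side-chain alkenes, or may give low facial selectivity. The fallback uses known chemistry, sets out from 24 and 26, and returns at 28. Compound 26 is protected with MOMCl/iPr2NEt to 1-methoxy-2,4-bis(methoxymethoxy)benzene F4. NBS brominates F4 at the position para to one OMOM group and ortho to the other, giving 1-bromo-5-methoxy-2,4-bis(methoxymethoxy)benzene F5. Bromine–lithium exchange (n-BuLi, −78 °C) gives [5-methoxy-2,4-bis(methoxymethoxy)phenyl]lithium F6, which with B(OMe)3 and then dilute HCl gives [5-methoxy-2,4-bis(methoxymethoxy)phenyl]boronic acid F7. Rhodium-catalysed asymmetric 1,4-addition of F7 to 24 ([Rh(OH)(cod)]2 with an electron-poor chiral bisphosphine of the MeO-BIPHEP type, antipode chosen for 2S) is an established way to make 2-arylchroman-4-ones from chromones and is expected to tolerate the isolated alkenes. It gives (2S)-5,7-dimethoxy-2-[5-methoxy-2,4-bis(methoxymethoxy)phenyl]-8-[(2R)-5-methyl-2-(prop-1-en-2-yl)hex-4-en-1-yl]-2,3-dihydro-4H-chromen-4-one F8. HCl in MeOH removes both MOM groups and gives 28.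

**Step 5 (conjunctive coupling).** The congested, electron-rich benzyl borate may undergo direct benzyl transfer to palladium instead of the 1,2-shift, or give low ee. The fallback replaces catalyst control by reagent control (lithiation–borylation), sets out from 8, and returns at 12. 4-Methylpent-3-en-1-ol is esterified with 2,4,6-triisopropylbenzoyl chloride to 4-methylpent-3-en-1-yl 2,4,6-triisopropylbenzoate F1. s-BuLi/(−)-sparteine in Et2O at −78 °C removes the pro-S proton to give (S)-1-lithio-4-methylpent-3-en-1-yl 2,4,6-triisopropylbenzoate F2. F2 adds to 8 with retention to give the lithium borate F3. On warming, the benzyl group shifts 1,2 from boron to carbon with inversion and expels the benzoate, giving (R)-12.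

**Step 12 (late demethylation).** The Lewis acid and heat could epimerise C2 through ring opening or attack the acid-sensitive diene side chain. The fallback moves the demethylation in front of the C2 arylation, sets out from 24, and returns at 30. MgI2·OEt2 in THF converts chromone 24, which has no C2 stereocentre to lose, into 5-hydroxy-7-methoxy-8-[(2R)-5-methyl-2-(prop-1-en-2-yl)hex-4-en-1-yl]-4H-chromen-4-one F9. F9 is then arylated with 26 under the conditions of step 11 and gives 30 directly. This fallback still depends on the step 11 chemistry.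

Further compounds
F1 | step 5 | 4-methylpent-3-en-1-yl 2,4,6-triisopropylbenzoate | CC(C)=CCCOC(=O)c1c(C(C)C)cc(C(C)C)cc1C(C)C
F2 | step 5 | (S)-1-lithio-4-methylpent-3-en-1-yl 2,4,6-triisopropylbenzoate (sparteine complex) | [Li][C@H](OC(=O)c1c(C(C)C)cc(C(C)C)cc1C(C)C)CC=C(C)C
F3 | step 5 | lithium [2,4-dimethoxy-6-(methoxymethoxy)benzyl][(1S)-4-methyl-1-(2,4,6-triisopropylbenzoyloxy)pent-3-en-1-yl](pinacolato)borate | [Li+].CC1(C)O[B-](Cc2c(OC)cc(OC)cc2OCOC)(OC1(C)C)[C@H](OC(=O)c1c(C(C)C)cc(C(C)C)cc1C(C)C)CC=C(C)C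
F4 | step 11 | 1-methoxy-2,4-bis(methoxymethoxy)benzene | COc1ccc(OCOC)cc1OCOC
F5 | step 11 | 1-bromo-5-methoxy-2,4-bis(methoxymethoxy)benzene | COc1cc(Br)c(OCOC)cc1OCOC
F6 | step 11 | [5-methoxy-2,4-bis(methoxymethoxy)phenyl]lithium | COc1cc([Li])c(OCOC)cc1OCOC
F7 | step 11 | [5-methoxy-2,4-bis(methoxymethoxy)phenyl]boronic acid | COc1cc(B(O)O)c(OCOC)cc1OCOC
F8 | step 11 | (2S)-5,7-dimethoxy-2-[5-methoxy-2,4-bis(methoxymethoxy)phenyl]-8-[(2R)-5-methyl-2-(prop-1-en-2-yl)hex-4-en-1-yl]-2,3-dihydro-4H-chromen-4-one | C=C(C)[C@H](CC=C(C)C)Cc1c(OC)cc(OC)c2c1O[C@H](c1cc(OC)c(OCOC)cc1OCOC)CC2=O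
F9 | step 12 | 5-hydroxy-7-methoxy-8-[(2R)-5-methyl-2-(prop-1-en-2-yl)hex-4-en-1-yl]-4H-chromen-4-one | C=C(C)[C@H](CC=C(C)C)Cc1c(OC)cc(O)c2c1OC=CC2=O
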